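The runs are calculated with constants of no real substance, noise included.

Set the life of E against the length of the run, and the late ratio becomes a count. In the steps thought possible, Q interconverts Z and X, G makes E from X and D, E passes to L, and G can turn into J.

- delta: Z 0.10 M; D 0.12 M; Q 1.9 mM; G 50 µM; the very flask that is asked about, followed so far
- flask: Z 0.10 M; D 0.120 M; Q 1.9 mM; G 50 µM; time 2.5 h

delta run (percent of the Z charged)

| time / min | L / % | E / % | Z / % |
|---|---|---|---|
| 6.00 | 3.9 | 9.9 | 52.5 |
| 20.0 | 29.8 | 9.0 | 24.7 |
| 40.0 | 49.4 | 3.4 | 17.6 |
| 50.0 | 51.8 | 0.6 | 15.3 |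
| 80.0 | 59.8 | 0 | 16.0 |

(standard deviation of a reading: 1 percentage point)

- ratio of L to E at 4.0 min
- ratio of L to E at 2.5 h

- the numbers in the tables scatter with a standard deviation of 1 percentage point
- steps thought possible: Z + Q <-> Q + X; D + G + X -> G + E; E -> L; G <-> J

How long does E live? From 20.0 min to 40.0 min, L rose 20 percentage points while E averaged 6.20%, so I read a lifetime of 6.33 min. That is far shorter than 2.5 h, so I treat late E as being at quasi-steady state. But 4.0 min is shorter than one lifetime, so I expect L still below E there.

How much has G done? By 80.0 min, the product per G charged reads 1200 turnovers.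

How much of that is still E? The last two readings give 31.2 turnovers per lifetime, the turnovers per G charged made while one E lives. Late L/E is then turnovers done over turnovers per lifetime.

Held at that pace to 2.5 h, this gives 49.4. But the pace, as read from L and E, fell 2.84-fold from the window of the lifetime to the window of the last two readings, and that fall carried on gives 483. I commit to a ratio between them.

The forecast gives 0.25 and 400, calling the second “a few hundred, and very uncertain”.

The flask gives 0.266 and 198.

    Z + Q ⇌ Q + X (K = 1.90, k = 1.10 /M/s)
    D + G + X → G + E (k = 370 /M²/s)
    E → L (k = 0.00270 /s)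
    G ⇌ J (K = 29.0, k = 8.70 × 10⁻⁴ /s)

The half-life of E by its passing into L alone, 0.071 h, is short against 2.5 h. The E standing in the flask at 2.5 h, 0.318%, counts 6.37 turnovers per lifetime, against 1270 done. The forecast's ratio corresponds to 3.17 per lifetime. In the neighbouring flask, with 2.0 × 10⁻⁵ M of G, E stands at 0.292% at 2.5 h. That counts 14.6 turnovers per lifetime, against 2000 done, and its ratio is 136.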